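**Retrosynthetic overview**

1. Locants are germacrane locants: ring A = ten-membered carbocycle C1–C10, ring B = butenolide O–C6–C7=C11–C12(=O), C13 = acetoxymethyl carbon. The enabling feature is C7, the β-carbon of ring B: an sp2 carbon flanked by two carbinol carbons (C6 with the lactone oxygen, C8 with the ester oxygen). C7 is therefore a vinylidene 1,1-dianion synthon, and a gem-dibromoalkene carrying C11–C13 can add first to a C6 aldehyde (ring B) and last to a C8 aldehyde (ring A).
2. Disconnections: C8–O ester (Steglich, last step); C7–C8 (Nozaki–Hiyama–Kishi closure of ring A); C6–C7 and C6–O (magnesium carbenoid addition to an epoxy aldehyde, then invertive lactonization); C8–C9 (allyl–vinyl Stille coupling on 8-bromogeranyl acetate, the vinyl group being the masked C8 aldehyde).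
3. Ring order: oxirane C1–C10 (Shi), oxirane C4–C5 (Sharpless), ring B, then ring A as the last ring of the skeleton; the side-chain oxirane arrives ready-made with (2S)-2-methyloxirane-2-carboxylic acid.
4. Stereocontrol: C1/C10 and C4/C5 by reagent, C6 by Felkin–Anh addition followed by SN2 inversion, C8 in the ring closure.

Key step: step 15

Step 1
Reactants: 1 geranyl acetate [(2E)-3,7-dimethylocta-2,6-dien-1-yl acetate]
Product: 2 (2E,6E)-8-hydroxy-3,7-dimethylocta-2,6-dien-1-yl acetate
Conditions: SeO2 (cat.), t-BuOOH, salicylic acid (cat.), CH2Cl2, 25 °C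
Reagents that add atoms: tert-butyl hydroperoxide, CC(C)(C)OO
Why: The Riley-type allylic oxidation (ene reaction, then [2,3]-sigmatropic shift) should hydroxylate the E-methyl group of the electron-rich distal olefin while the acetate-deactivated olefin stays untouched; no stereocentre is formed.

Step 2
Reactants: 2 (2E,6E)-8-hydroxy-3,7-dimethylocta-2,6-dien-1-yl acetate
Product: 3 (2E,6E)-8-bromo-3,7-dimethylocta-2,6-dien-1-yl acetate
Conditions: CBr4, PPh3, CH2Cl2, 0 °C
Reagents that add atoms: tetrabromomethane, BrC(Br)(Br)Br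
Why: The Appel reaction replaces the primary allylic hydroxyl by bromide through SN2 displacement of the oxyphosphonium group, without allylic transposition; no stereocentre is formed.

Step 3
Reactants: 3 (2E,6E)-8-bromo-3,7-dimethylocta-2,6-dien-1-yl acetate
Product: 4 (2E,6E)-3,7-dimethyldeca-2,6,9-trien-1-yl acetate
Conditions: tributyl(vinyl)stannane, Pd2(dba)3 (2.5 mol %), P(2-furyl)3 (10 mol %), THF, 50 °C
Reagents that add atoms: tributyl(vinyl)stannane, C=C[Sn](CCCC)(CCCC)CCCC
Why: The Stille allyl–vinyl coupling should deliver the vinyl group to the less substituted terminus of the π-allylpalladium intermediate with retention of the 6E geometry, the allylic bromide ionizing much faster than the allylic acetate; no stereocentre is formed.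

Step 4
Reactants: 4 (2E,6E)-3,7-dimethyldeca-2,6,9-trien-1-yl acetate
Product: 5 (2E)-3-methyl-5-[(2R,3R)-3-methyl-3-(prop-2-en-1-yl)oxiran-2-yl]pent-2-en-1-yl acetate
Conditions: Shi ketone (D-fructose-derived, 30 mol %), KHSO5 (Oxone), K2CO3, Bu4NHSO4 (cat.), MeCN–dimethoxymethane–aq. Na2B4O7 buffer (pH 10.5), 0 °C
Reagents that add atoms: potassium peroxymonosulfate, [K+].[O-]S(=O)(=O)OO
Why: The Shi asymmetric epoxidation should oxidize only the electron-rich C1=C10 olefin (the acetate-bearing olefin is deactivated and monosubstituted olefins are poor substrates), and the spiro transition state of the dioxirane from the D-fructose-derived ketone sets C1 and C10 as the (R,R)-oxirane by reagent control.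

Step 5
Reactants: 5 (2E)-3-methyl-5-[(2R,3R)-3-methyl-3-(prop-2-en-1-yl)oxiran-2-yl]pent-2-en-1-yl acetate
Product: 6 (2E)-3-methyl-5-[(2R,3R)-3-methyl-3-(prop-2-en-1-yl)oxiran-2-yl]pent-2-en-1-ol
Conditions: K2CO3 (cat.), MeOH, 0 °C
Reagents that add atoms: none
Why: Zemplén-type transesterification removes the acetate without touching the oxirane; no stereocentre changes.

Step 6
Reactants: 6 (2E)-3-methyl-5-[(2R,3R)-3-methyl-3-(prop-2-en-1-yl)oxiran-2-yl]pent-2-en-1-ol
Product: 7 [(2R,3R)-3-methyl-3-{2-[(2R,3R)-3-methyl-3-(prop-2-en-1-yl)oxiran-2-yl]ethyl}oxiran-2-yl]methanol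
Conditions: Ti(OiPr)4 (10 mol %), D-(−)-diethyl tartrate (12 mol %), t-BuOOH, 4 Å MS, CH2Cl2, −20 °C
Reagents that add atoms: tert-butyl hydroperoxide, CC(C)(C)OO
Why: The Sharpless asymmetric epoxidation acts only on the allylic alcohol olefin and, with D-(−)-diethyl tartrate, delivers oxygen to the face that gives the (2R,3R)-epoxy alcohol (C4 and C5) by reagent control, independent of the remote oxirane.

Step 7
Reactants: 7 [(2R,3R)-3-methyl-3-{2-[(2R,3R)-3-methyl-3-(prop-2-en-1-yl)oxiran-2-yl]ethyl}oxiran-2-yl]methanol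
Product: 8 (2S,3R)-3-methyl-3-{2-[(2R,3R)-3-methyl-3-(prop-2-en-1-yl)oxiran-2-yl]ethyl}oxirane-2-carbaldehyde
Conditions: Dess–Martin periodinane, pyridine, CH2Cl2, 0 °C
Reagents that add atoms: none
Why: The Dess–Martin oxidation gives the α,β-epoxy aldehyde under buffered, non-epimerizing conditions; no stereocentre changes (the descriptor at the formyl-bearing carbon changes only through CIP priority).

Step 8
Reactants: 9 tert-butyl acrylate (tert-butyl prop-2-enoate)
Product: 10 tert-butyl 2-(hydroxymethyl)prop-2-enoate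
Conditions: aq. formaldehyde, DABCO, 1,4-dioxane–H2O, 25 °C
Reagents that add atoms: formaldehyde, C=O
Why: The Morita–Baylis–Hillman reaction of the acrylate with formaldehyde installs C13 at the α-carbon; no stereocentre is formed.

Step 9
Reactants: 10 tert-butyl 2-(hydroxymethyl)prop-2-enoate
Product: 11 tert-butyl 2-(acetoxymethyl)prop-2-enoate
Conditions: Ac2O, pyridine, DMAP (cat.), CH2Cl2, 0 °C
Reagents that add atoms: acetic anhydride, CC(=O)OC(C)=O
Why: DMAP-catalysed acyl transfer acetylates the primary alcohol, so the C13 acetate of the target is in place from the outset; no stereocentre is formed.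

Step 10
Reactants: 11 tert-butyl 2-(acetoxymethyl)prop-2-enoate
Product: 13 tert-butyl 3-acetoxy-2-oxopropanoate, via ozonide 12 (not isolated)
Conditions: O3, CH2Cl2, −78 °C; then Me2S, −78 → 20 °C
Reagents that add atoms: ozone, [O-][O+]=O
Why: Ozonolysis (Criegee mechanism) of the 1,1-disubstituted acrylate olefin with reductive work-up gives the α-keto ester, whose keto carbon is C11; no stereocentre is formed.

Step 11
Reactants: 13 tert-butyl 3-acetoxy-2-oxopropanoate
Product: 14 tert-butyl 2-(acetoxymethyl)-3,3-dibromoprop-2-enoate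
Conditions: CBr4, PPh3, CH2Cl2, 0 °C
Reagents that add atoms: tetrabromomethane, BrC(Br)(Br)Br
Why: The Ramirez dibromo-olefination (first stage of the Corey–Fuchs sequence) works well on the activated keto group of α-keto esters and introduces C7 as a CBr2 group; no stereocentre is formed.

Step 12
Reactants: 14 tert-butyl 2-(acetoxymethyl)-3,3-dibromoprop-2-enoate; 8 (2S,3R)-3-methyl-3-{2-[(2R,3R)-3-methyl-3-(prop-2-en-1-yl)oxiran-2-yl]ethyl}oxirane-2-carbaldehyde
Product: 16 tert-butyl (2E,4S)-2-(acetoxymethyl)-3-bromo-4-hydroxy-4-[(2R,3R)-3-methyl-3-{2-[(2R,3R)-3-methyl-3-(prop-2-en-1-yl)oxiran-2-yl]ethyl}oxiran-2-yl]but-2-enoate, via magnesium carbenoid 15 (not isolated)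
Conditions: i-PrMgCl·LiCl (1.05 equiv), THF, −78 °C; then 8, −78 °C; then AcOH, −78 °C
Reagents that add atoms: none
Why: Bromine–magnesium exchange is directed by chelation to the bromine cis to the ester and gives a configurationally defined magnesium carbenoid, which adds 1,2 to the aldehyde in the Felkin–Anh (Cornforth) sense, anti to the oxirane C–O bond and reinforced by the cis methyl group on C4, so that C6 should be set as the anti (erythro) carbinol while the tert-butyl ester resists lactonization at −78 °C.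

Step 13
Reactants: 16 tert-butyl (2E,4S)-2-(acetoxymethyl)-3-bromo-4-hydroxy-4-[(2R,3R)-3-methyl-3-{2-[(2R,3R)-3-methyl-3-(prop-2-en-1-yl)oxiran-2-yl]ethyl}oxiran-2-yl]but-2-enoate
Product: 18 [(5R)-4-bromo-5-[(2R,3R)-3-methyl-3-{2-[(2R,3R)-3-methyl-3-(prop-2-en-1-yl)oxiran-2-yl]ethyl}oxiran-2-yl]-2-oxo-2,5-dihydrofuran-3-yl]methyl acetate, via mesylate 17 (not isolated)
Conditions: MsCl, Et3N, CH2Cl2, −40 °C; then 2,6-lutidine, MeCN, 60 °C
Reagents that add atoms: none
Why: After sulfonate activation the carbonyl oxygen of the cis tert-butyl ester displaces the mesylate in a 5-exo-tet neighbouring-group SN2 reaction with loss of 2-methylpropene, which closes ring B with inversion at C6 and turns the anti into the required syn relationship between O6 and the C4–C5 oxirane.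

Step 14
Reactants: 18 [(5R)-4-bromo-5-[(2R,3R)-3-methyl-3-{2-[(2R,3R)-3-methyl-3-(prop-2-en-1-yl)oxiran-2-yl]ethyl}oxiran-2-yl]-2-oxo-2,5-dihydrofuran-3-yl]methyl acetate
Product: 20 [(5R)-4-bromo-5-[(2R,3R)-3-methyl-3-{2-[(2R,3R)-3-methyl-3-(2-oxoethyl)oxiran-2-yl]ethyl}oxiran-2-yl]-2-oxo-2,5-dihydrofuran-3-yl]methyl acetate, via ozonide 19 (not isolated)
Conditions: O3, CH2Cl2, −78 °C; then PPh3, −78 → 20 °C
Reagents that add atoms: ozone, [O-][O+]=O
Why: Ozonolysis should cleave only the terminal vinyl group, the sole electron-rich olefin left, because the tetrasubstituted bromo-butenolide olefin is electron-poor, and the neutral PPh3 work-up spares the β,γ-epoxy aldehyde, which is used at once; no stereocentre changes.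

Step 15
Reactants: 20 [(5R)-4-bromo-5-[(2R,3R)-3-methyl-3-{2-[(2R,3R)-3-methyl-3-(2-oxoethyl)oxiran-2-yl]ethyl}oxiran-2-yl]-2-oxo-2,5-dihydrofuran-3-yl]methyl acetate
Product: 21 (1R,4R,5R,6S,8S,10R)-13-acetoxy-1,10:4,5-diepoxy-8-hydroxygermacr-7(11)-en-12,6-olide
Conditions: CrCl2 (10 equiv), NiCl2 (2 mol %), DMSO–THF 3:1, 25 °C, syringe-pump addition of 20 (final 2 mM)
Reagents that add atoms: none
Why: CrCl2 reduces NiCl2 to zerovalent nickel, which inserts into the activated C7–Br bond of ring B, and transmetalation gives a C7 alkenyl species of trivalent chromium that adds to the tethered C8 aldehyde, so the second bond of the C7 vinylidene linchpin is made after ring B is in place. The closest known reaction type is the Nozaki–Hiyama–Kishi macrocyclization of alkenyl halides, β-halo enoates included, onto aldehydes, a standard entry to medium carbocycles that tolerates esters, oxiranes and enolizable aldehydes. Ring A is the only ring closed and it closes in the 10-exo-trig mode (C7 attacks the C8 carbonyl carbon, the C=O bond staying outside the ring). The single new stereocentre C8 is controlled by C6 through a closed four-centre transition state: the tether reaches C7 from the face of ring B that carries C5, and chromium, bound to the aldehyde oxygen and to the C13 acetate oxygen, keeps the C8–O bond in the plane of ring B on the C11 side, so that H8 ends on the face of H6 and the 8S carbinol (O6 and O8 cis) should result. The step needs chemoselectivity (only the C–Br bond is activated, and the alkenylchromium adds to the aldehyde but not to lactone, acetate or oxiranes), ring closure over oligomerization (slow addition at high dilution, with the two trans-oxiranes and planar ring B leaving few free rotors) and an untouched C6, which the neutral, non-basic medium secures.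

Step 16
Reactants: 22 (R)-2-methylglycidol [(2R)-(2-methyloxiran-2-yl)methanol]
Product: 23 (2S)-2-methyloxirane-2-carboxylic acid
Conditions: TEMPO (cat.), NaOCl (cat.), NaClO2, MeCN–phosphate buffer (pH 6.7), 35 °C
Reagents that add atoms: sodium chlorite, [Na+].[O-]Cl=O
Why: The TEMPO-catalysed oxidation with NaClO2 as terminal oxidant takes the primary alcohol to the acid near neutral pH without opening the oxirane; the quaternary stereocentre is untouched (R becomes S only through the priority change).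

Step 17
Reactants: 21 (1R,4R,5R,6S,8S,10R)-13-acetoxy-1,10:4,5-diepoxy-8-hydroxygermacr-7(11)-en-12,6-olide; 23 (2S)-2-methyloxirane-2-carboxylic acid
Product: 24 (1R,4R,5R,6S,8S,10R)-13-acetoxy-1,10:4,5-diepoxy-8-[(2S)-2-methyloxirane-2-carbonyloxy]germacr-7(11)-en-12,6-olide (target)
Conditions: DCC, DMAP (cat.), CH2Cl2, 0 → 20 °C
Reagents that add atoms: none
Why: The Steglich esterification acylates the C8 hydroxyl with retention at C8 under mild conditions that spare the three oxiranes, the acetate and ring B.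

**Compound list**

1 | geranyl acetate, (2E)-3,7-dimethylocta-2,6-dien-1-yl acetate | CC(=O)OC/C=C(\C)CCC=C(C)C | starting material
2 | (2E,6E)-8-hydroxy-3,7-dimethylocta-2,6-dien-1-yl acetate | CC(=O)OC/C=C(\C)CC/C=C(\C)CO | intermediate
3 | (2E,6E)-8-bromo-3,7-dimethylocta-2,6-dien-1-yl acetate | CC(=O)OC/C=C(\C)CC/C=C(\C)CBr | intermediate
4 | (2E,6E)-3,7-dimethyldeca-2,6,9-trien-1-yl acetate | CC(=O)OC/C=C(\C)CC/C=C(\C)CC=C | intermediate
5 | (2E)-3-methyl-5-[(2R,3R)-3-methyl-3-(prop-2-en-1-yl)oxiran-2-yl]pent-2-en-1-yl acetate | C=CC[C@@]1(C)O[C@@H]1CC/C(C)=C/COC(C)=O | intermediate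
6 | (2E)-3-methyl-5-[(2R,3R)-3-methyl-3-(prop-2-en-1-yl)oxiran-2-yl]pent-2-en-1-ol | C=CC[C@@]1(C)O[C@@H]1CC/C(C)=C/CO | intermediate
7 | [(2R,3R)-3-methyl-3-{2-[(2R,3R)-3-methyl-3-(prop-2-en-1-yl)oxiran-2-yl]ethyl}oxiran-2-yl]methanol | C=CC[C@@]1(C)O[C@@H]1CC[C@@]2(C)O[C@@H]2CO | intermediate
8 | (2S,3R)-3-methyl-3-{2-[(2R,3R)-3-methyl-3-(prop-2-en-1-yl)oxiran-2-yl]ethyl}oxirane-2-carbaldehyde | C=CC[C@@]1(C)O[C@@H]1CC[C@@]2(C)O[C@@H]2C=O | intermediate
9 | tert-butyl acrylate | C=CC(=O)OC(C)(C)C | starting material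
10 | tert-butyl 2-(hydroxymethyl)prop-2-enoate | C=C(CO)C(=O)OC(C)(C)C | intermediate
11 | tert-butyl 2-(acetoxymethyl)prop-2-enoate | C=C(COC(C)=O)C(=O)OC(C)(C)C | intermediate
12 | tert-butyl 3-(acetoxymethyl)-1,2,4-trioxolane-3-carboxylate (ozonide of 11) | CC(=O)OCC1(OCOO1)C(=O)OC(C)(C)C | intermediate
13 | tert-butyl 3-acetoxy-2-oxopropanoate | CC(=O)OCC(=O)C(=O)OC(C)(C)C | intermediate
14 | tert-butyl 2-(acetoxymethyl)-3,3-dibromoprop-2-enoate | CC(=O)OCC(=C(Br)Br)C(=O)OC(C)(C)C | intermediate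
15 | [(1E)-3-acetoxy-1-bromo-2-(tert-butoxycarbonyl)prop-1-en-1-yl]magnesium chloride (magnesium cis to the ester) | CC(=O)OC/C(=C(\Br)[Mg]Cl)C(=O)OC(C)(C)C | intermediate
16 | tert-butyl (2E,4S)-2-(acetoxymethyl)-3-bromo-4-hydroxy-4-[(2R,3R)-3-methyl-3-{2-[(2R,3R)-3-methyl-3-(prop-2-en-1-yl)oxiran-2-yl]ethyl}oxiran-2-yl]but-2-enoate (anti epoxy alcohol) | C=CC[C@@]1(C)O[C@@H]1CC[C@@]2(C)O[C@@H]2[C@H](O)/C(Br)=C(/COC(C)=O)C(=O)OC(C)(C)C | intermediate
17 | tert-butyl (2E,4S)-2-(acetoxymethyl)-3-bromo-4-(methanesulfonyloxy)-4-[(2R,3R)-3-methyl-3-{2-[(2R,3R)-3-methyl-3-(prop-2-en-1-yl)oxiran-2-yl]ethyl}oxiran-2-yl]but-2-enoate | C=CC[C@@]1(C)O[C@@H]1CC[C@@]2(C)O[C@@H]2[C@H](OS(C)(=O)=O)/C(Br)=C(/COC(C)=O)C(=O)OC(C)(C)C | intermediate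
18 | [(5R)-4-bromo-5-[(2R,3R)-3-methyl-3-{2-[(2R,3R)-3-methyl-3-(prop-2-en-1-yl)oxiran-2-yl]ethyl}oxiran-2-yl]-2-oxo-2,5-dihydrofuran-3-yl]methyl acetate | C=CC[C@@]1(C)O[C@@H]1CC[C@@]2(C)O[C@@H]2[C@H]3OC(=O)C(COC(C)=O)=C3Br | intermediate
19 | ozonide of 18: [(5R)-4-bromo-5-[(2R,3R)-3-methyl-3-{2-[(2R,3R)-3-methyl-3-(1,2,4-trioxolan-3-ylmethyl)oxiran-2-yl]ethyl}oxiran-2-yl]-2-oxo-2,5-dihydrofuran-3-yl]methyl acetate (trioxolane carbon unspecified) | C1OC(OO1)C[C@@]2(C)O[C@@H]2CC[C@@]3(C)O[C@@H]3[C@H]4OC(=O)C(COC(C)=O)=C4Br | intermediate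
20 | [(5R)-4-bromo-5-[(2R,3R)-3-methyl-3-{2-[(2R,3R)-3-methyl-3-(2-oxoethyl)oxiran-2-yl]ethyl}oxiran-2-yl]-2-oxo-2,5-dihydrofuran-3-yl]methyl acetate | O=CC[C@@]1(C)O[C@@H]1CC[C@@]2(C)O[C@@H]2[C@H]3OC(=O)C(COC(C)=O)=C3Br | intermediate
21 | (1R,4R,5R,6S,8S,10R)-13-acetoxy-1,10:4,5-diepoxy-8-hydroxygermacr-7(11)-en-12,6-olide | CC(=O)OCC1=C2[C@@H](O)C[C@@]3(C)O[C@@H]3CC[C@@]3(C)O[C@@H]3[C@H]2OC1=O | intermediate
22 | (R)-2-methylglycidol, (2R)-(2-methyloxiran-2-yl)methanol | OC[C@]1(C)CO1 | starting material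
23 | (2S)-2-methyloxirane-2-carboxylic acid | OC(=O)[C@]1(C)CO1 | intermediate
24 | (1R,4R,5R,6S,8S,10R)-13-acetoxy-1,10:4,5-diepoxy-8-[(2S)-2-methyloxirane-2-carbonyloxy]germacr-7(11)-en-12,6-olide | CC(=O)OCC1=C2[C@@H](OC(=O)[C@]3(C)CO3)C[C@@]3(C)O[C@@H]3CC[C@@]3(C)O[C@@H]3[C@H]2OC1=O | target

**Step count and risks**

Total step count: 17. Longest linear sequence: 12 steps (steps 1–7, 12–15 and 17, from geranyl acetate).

The three steps most likely to fail:

Step 15. The facial selectivity at C8 in the ring-closing addition may be poor or reversed, because the sense of 1,3-induction across the sp2 carbon C7 rests on a transition-state model and not on a direct precedent. The fallback makes both epimers converge. It sets out from 20: the ring closure then gives mainly (1R,4R,5R,6S,8R,10R)-13-acetoxy-1,10:4,5-diepoxy-8-hydroxygermacr-7(11)-en-12,6-olide F1. F1 is esterified with 23 under Mitsunobu conditions (PPh3, DIAD, toluene, 0 °C), which inverts C8, and the route comes back at 24.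

Step 12. The hindered carbenoid may add to the epoxy aldehyde with poor facial selectivity (anti against syn), giving a mixture of C6 epimers. The fallback sets out from 14 and 8. The crude epimer mixture is oxidized (Dess–Martin periodinane, pyridine, CH2Cl2) to the epoxy ketone tert-butyl (2E)-2-(acetoxymethyl)-3-bromo-4-[(2S,3R)-3-methyl-3-{2-[(2R,3R)-3-methyl-3-(prop-2-en-1-yl)oxiran-2-yl]ethyl}oxiran-2-yl]-4-oxobut-2-enoate F2. F2 is reduced with Zn(BH4)2 (Et2O, −30 °C); this chelation-controlled reduction of α,β-epoxy ketones is anti-selective, and the route comes back at 16.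

Step 13. The activated C6 centre may ionize, or the neighbouring oxirane may take part, instead of clean SN2 closure, with loss of configuration at C6. The fallback separates inversion from ring closure and sets out from 16. Mitsunobu inversion with chloroacetic acid (PPh3, DIAD, toluene, 0 °C) gives the inverted chloroacetate tert-butyl (2E,4R)-2-(acetoxymethyl)-3-bromo-4-(chloroacetoxy)-4-[(2R,3R)-3-methyl-3-{2-[(2R,3R)-3-methyl-3-(prop-2-en-1-yl)oxiran-2-yl]ethyl}oxiran-2-yl]but-2-enoate F3. Selective removal of the chloroacetate in the presence of the acetate (thiourea, NaHCO3, EtOH, 40 °C) gives the syn alcohol tert-butyl (2E,4R)-2-(acetoxymethyl)-3-bromo-4-hydroxy-4-[(2R,3R)-3-methyl-3-{2-[(2R,3R)-3-methyl-3-(prop-2-en-1-yl)oxiran-2-yl]ethyl}oxiran-2-yl]but-2-enoate F4. F4 lactonizes with retention on mild acid catalysis (PPTS, toluene, 60 °C), and the route comes back at 18.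

Further compounds
F1 | step 15 | (1R,4R,5R,6S,8R,10R)-13-acetoxy-1,10:4,5-diepoxy-8-hydroxygermacr-7(11)-en-12,6-olide | CC(=O)OCC1=C2[C@H](O)C[C@@]3(C)O[C@@H]3CC[C@@]3(C)O[C@@H]3[C@H]2OC1=O
F2 | step 12 | tert-butyl (2E)-2-(acetoxymethyl)-3-bromo-4-[(2S,3R)-3-methyl-3-{2-[(2R,3R)-3-methyl-3-(prop-2-en-1-yl)oxiran-2-yl]ethyl}oxiran-2-yl]-4-oxobut-2-enoate | C=CC[C@@]1(C)O[C@@H]1CC[C@@]2(C)O[C@@H]2C(=O)/C(Br)=C(/COC(C)=O)C(=O)OC(C)(C)C
F3 | step 13 | tert-butyl (2E,4R)-2-(acetoxymethyl)-3-bromo-4-(chloroacetoxy)-4-[(2R,3R)-3-methyl-3-{2-[(2R,3R)-3-methyl-3-(prop-2-en-1-yl)oxiran-2-yl]ethyl}oxiran-2-yl]but-2-enoate | C=CC[C@@]1(C)O[C@@H]1CC[C@@]2(C)O[C@@H]2[C@@H](OC(=O)CCl)/C(Br)=C(/COC(C)=O)C(=O)OC(C)(C)C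
F4 | step 13 | tert-butyl (2E,4R)-2-(acetoxymethyl)-3-bromo-4-hydroxy-4-[(2R,3R)-3-methyl-3-{2-[(2R,3R)-3-methyl-3-(prop-2-en-1-yl)oxiran-2-yl]ethyl}oxiran-2-yl]but-2-enoate | C=CC[C@@]1(C)O[C@@H]1CC[C@@]2(C)O[C@@H]2[C@@H](O)/C(Br)=C(/COC(C)=O)C(=O)OC(C)(C)C
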